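Incoming ligand is the limiting reagent in these flasks: it exchanges onto the starting complex, then onto the complex with one exchanged and the complex with two exchanged, while the protic impurity quenches it, leaving ligand turns starting complex into side product A, and starting complex with complex with one exchanged gives side product B.

| flask | starting complex | incoming ligand | leaving ligand | protic impurity | remark | time |
|---|---|---|---|---|---|---|
| alder | 0.30 M | 0.33 M | 1.5 M | 0.15 M | run made earlier |  |
| elm | 0.20 M | 0.33 M | 1.5 M | 0.15 M | run made earlier |  |
| oak | 0.45 M | 0.33 M | 1.5 M | 0.15 M | run made earlier |  |
| maple | 0.30 M | 0.49 M | 1.5 M | 0.15 M | run made earlier |  |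
| south-west | 0.30 M (fed, over 1.5 h) | 0.330 M | 1.50 M | 0.150 M | all else is in the flask from the start; the feed brings no volume worth counting | 4.0 h |
| south | 0.30 M (fed, over 10 min) | 0.330 M | 1.50 M | 0.150 M | all else is in the flask from the start; the feed brings no volume worth counting | 4.0 h |
| south-east | 0.30 M | 0.330 M | 1.50 M | 0.150 M | everything together at the start | 4.0 h |
| west | 0.30 M | 0.330 M (fed, over 1.5 h) | 1.50 M | 0.150 M | all else is in the flask from the start; the feed brings no volume worth counting | 4.0 h |

| run | time / h | complex with one exchanged / % | complex with two exchanged / % |
|---|---|---|---|
| alder | 0.667 | 17 | 19 |
| alder | 1.33 | 13 | 18 |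
| alder | 2.00 | 12 | 19 |
| alder | 2.50 | 13 | 15 |
| alder | 3.00 | 16 | 17 |
| alder | 4.00 | 15 | 18 |
| elm | 0.333 | 23 | 25 |
| elm | 1.00 | 19 | 23 |
| elm | 1.50 | 20 | 26 |
| elm | 2.50 | 18 | 26 |
| elm | 4.00 | 14 | 27 |
| elm | 5.00 | 15 | 28 |
| oak | 0.833 | 17 | 13 |
| oak | 1.50 | 10 | 13 |
| oak | 2.50 | 10 | 9 |
| oak | 3.00 | 12 | 12 |
| oak | 4.00 | 7 | 12 |
| oak | 5.00 | 10 | 10 |
| maple | 0.417 | 20 | 28 |
| maple | 0.667 | 17 | 32 |
| maple | 1.33 | 17 | 27 |
| maple | 2.50 | 18 | 31 |
| maple | 5.00 | 15 | 26 |

(scatter of a reading: 2 percentage points)

- a species is counted by the starting complex in it: one side product B counts as two
- reactions considered so far: starting complex + incoming ligand -> leaving ligand + complex with one exchanged; complex with one exchanged + incoming ligand -> leaving ligand + complex with two exchanged; complex with two exchanged + incoming ligand -> leaving ligand + complex with three exchanged; leaving ligand + starting complex -> side product A; starting complex + complex with one exchanged -> side product B; protic impurity + incoming ligand -> quenched reagent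

* which flask leads in share of complex with one exchanged in complex with one exchanged plus complex with two exchanged ("all alike" within 1.5 percentage points) (south-west / south / south-east / west / all alike)
* share of complex with one exchanged in complex with one exchanged plus complex with two exchanged at the end, south-west
* share of complex with one exchanged in complex with one exchanged plus complex with two exchanged at the end, south
* share of complex with one exchanged in complex with one exchanged plus complex with two exchanged at the end, south-east
* share of complex with one exchanged in complex with one exchanged plus complex with two exchanged at the end, west

We take one clock from the runs. In the elm run the complex with two exchanged reads 25% at the first reading, 0.333 h, and 28% at the last, so we take that first time, a reading with its scatter, as our rough estimate of the time the elm batch needs to take up its ligand. That estimate gives a mean uptake rate of about 0.991 M h⁻¹ in the elm run, and we expect the rate to fall as ligand and its partners fall. The slow feed in west delivers 0.220 M h⁻¹, which is slower than that estimated uptake of the elm run, so we expect the feed to set the pace in west. We therefore count turnovers of this clock, and our 4.50 is the feed count, the feed time divided by the uptake time. The quick feed has a count of 0.501, below one, while the slow feed stands above it. We apply the same count to the feed of complex in south-west and south as to the feed of ligand in west, although the clock comes from a batch with everything present. Our own reckoning gives a direction and no percentage: south stays close to south-east, while south-west and west fall well below it.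

The forecast gave 10% for south-west, 36% for south, 44% for south-east and 30% for west, so that south-east leads, and it reasoned for west that “the early feed goes to quench while starting complex decays”. It places south 8 percentage points below south-east, where our count expected the two close together.

The flasks give 25.3% for south-west, 41.4% for south, 43.3% for south-east and 28.1% for west, so south-east leads.

    starting complex + incoming ligand → leaving ligand + complex with one exchanged (k = 0.0109 M⁻¹ s⁻¹)
    complex with one exchanged + incoming ligand → leaving ligand + complex with two exchanged (k = 0.0175 M⁻¹ s⁻¹)
    complex with two exchanged + incoming ligand → leaving ligand + complex with three exchanged (k = 0.00810 M⁻¹ s⁻¹)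
    leaving ligand + starting complex → side product A (k = 1.72 × 10⁻⁴ M⁻¹ s⁻¹)
    starting complex + complex with one exchanged → side product B (k = 0.00182 M⁻¹ s⁻¹)
    protic impurity + incoming ligand → quenched reagent (k = 0.0147 M⁻¹ s⁻¹)

West ends with 56.2% of side product A, against 36.4% in south-east. South, at count 0.501, lies 1.9 points below south-east, whereas south-west and west, at count 4.50, lie 18 points and 15 points below it.

West with its feed shortened to 0.150 h has a count of 0.450, below one like south, so the count places it beside south-east. Computed, that flask gives 42.8%.

The numbers in the tables were computed on assumed constants, noise included.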